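**Retrosynthetic overview**

1. Last operations: removal of two triethylsilyl ethers, and before that a cut of the central C(sp2)–C(sp2) single bond of the heptaene. This is the bond between the CH=CH unit of the ring‑alkynyl dienyl arm and the CH=CH unit of the trienyl‑furanone arm. The cut gives a C16 terminal dienediyne and a C21 (E)‑iodotrienyl ylidenefuranone, joined by a one‑pot hydrozirconation / Zr‑to‑Zn exchange / Negishi coupling that forms the bond and sets the adjacent E alkene.
2. Enabling feature: the four carbons around that bond are all unsubstituted CH of two E‑CH=CH units, so the left terminus can be carried as a C≡CH carbon (cis H–Zr addition gives E) and the right as (E)‑CH=CH–I. The left half has no carbonyl, only the hindered ring‑bound C≡C, while the furanone ring and the oxirane ring sit on the iodide half, which never meets Zr–H.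
3. Right half: the purchased furan‑2(5H)‑one ring is brominated at C3, its Z‑ylidene is installed by vinylogous aldol/elimination with a stannyl dienal, the oxirane‑bearing alkenyl group is attached at C3 by a second hydrozirconation/Negishi coupling, then tin is exchanged for iodine.
4. Both six‑membered rings come from one enol triflate of (4R,6R)‑actinol: Sonogashira coupling and Colvin homologation give the left half; carbonylation, reduction, Katsuki–Sharpless epoxidation, oxidation and Ohira–Bestmann alkynylation give the right ring.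
5. Ring order: the two carbocycles and the furanone are bought as rings; the oxirane (step 8) is the only ring made, and no ring is closed at or after the key step.

Key step: step 17

Remark: (4R,6R)‑actinol, (2E)‑3‑methylpent‑2‑en‑4‑yn‑1‑ol, (E)‑3‑(tributylstannyl)prop‑2‑en‑1‑ol, furan‑2(5H)‑one and 2‑(triphenylphosphoranylidene)propanal are taken as purchasable, and all polyenes from step 13 on are to be handled under argon in the dark.

**Route**

Step 1
Reactants: 1 (4R,6R)-4-hydroxy-2,2,6-trimethylcyclohexan-1-one (actinol)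
Product: 2 (4R,6R)-2,2,6-trimethyl-4-(triethylsilyloxy)cyclohexan-1-one
Conditions: Et3SiCl, imidazole, DMF, 0 °C to rt
Reagents that add atoms: chlorotriethylsilane, CC[Si](Cl)(CC)CC
Why: Standard silylation of an unhindered secondary alcohol gives an ether that should survive the bases, organometallics and mild oxidants of the route and still leave under near‑neutral fluoride conditions at the end.

Step 2
Reactants: 2 (4R,6R)-2,2,6-trimethyl-4-(triethylsilyloxy)cyclohexan-1-one
Product: 4 (4R)-2,6,6-trimethyl-4-(triethylsilyloxy)cyclohex-1-en-1-yl trifluoromethanesulfonate, via lithium enolate 3 (not isolated)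
Conditions: LiN(i-Pr)2, THF, −78 to 0 °C; then PhNTf2, 0 °C to rt
Reagents that add atoms: N-phenylbis(trifluoromethanesulfonimide), O=S(=O)(N(c1ccccc1)S(=O)(=O)C(F)(F)F)C(F)(F)F
Why: Enolate O‑triflation is regiochemically unambiguous because only C6 carries an α‑hydrogen (C2 is quaternary); the C6 stereocentre is erased on purpose and C4 is untouched.

Step 3
Reactants: 4 (4R)-2,6,6-trimethyl-4-(triethylsilyloxy)cyclohex-1-en-1-yl trifluoromethanesulfonate; 5 (2E)-3-methylpent-2-en-4-yn-1-ol
Product: 6 (2E)-3-methyl-5-[(4R)-2,6,6-trimethyl-4-(triethylsilyloxy)cyclohex-1-en-1-yl]pent-2-en-4-yn-1-ol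
Conditions: Pd(PPh3)4 (5 mol%), CuI (10 mol%), i-Pr2NH, DMF, rt
Reagents that add atoms: none
Why: Sonogashira coupling of a cyclohexenyl triflate with a terminal enyne should tolerate the free primary alcohol and leave the E alkene of 5 unchanged.

Step 4
Reactants: 6 (2E)-3-methyl-5-[(4R)-2,6,6-trimethyl-4-(triethylsilyloxy)cyclohex-1-en-1-yl]pent-2-en-4-yn-1-ol
Product: 7 (2E)-3-methyl-5-[(4R)-2,6,6-trimethyl-4-(triethylsilyloxy)cyclohex-1-en-1-yl]pent-2-en-4-ynal
Conditions: MnO2 (excess), CH2Cl2, rt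
Reagents that add atoms: none
Why: Allylic oxidation with MnO2 is selective for the allylic primary alcohol and should not isomerise the E alkene or touch the silyl ether.

Step 5
Reactants: 7 (2E)-3-methyl-5-[(4R)-2,6,6-trimethyl-4-(triethylsilyloxy)cyclohex-1-en-1-yl]pent-2-en-4-ynal
Product: 8 triethyl({(1R)-3,5,5-trimethyl-4-[(3E)-3-methylhex-3-ene-1,5-diyn-1-yl]cyclohex-3-en-1-yl}oxy)silane
Conditions: Me3SiCHN2, LiN(i-Pr)2, THF, −78 °C; then 7, −78 to 0 °C
Reagents that add atoms: (trimethylsilyl)diazomethane, C[Si](C)(C)C=[N+]=[N-]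
Why: The Colvin rearrangement (1,2‑addition of the lithiated diazo reagent, Peterson‑type loss of silanolate, nitrogen loss and 1,2‑hydrogen shift of the alkylidene carbene) converts enals into terminal enynes without methanol, so conjugate addition to the enal is avoided.

Step 6
Reactants: 4 (4R)-2,6,6-trimethyl-4-(triethylsilyloxy)cyclohex-1-en-1-yl trifluoromethanesulfonate
Product: 9 methyl (4R)-2,6,6-trimethyl-4-(triethylsilyloxy)cyclohex-1-ene-1-carboxylate
Conditions: Pd(OAc)2 (5 mol%), PPh3 (10 mol%), CO (1 atm), Et3N, MeOH–DMF, 60 °C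
Reagents that add atoms: carbon monoxide, [C-]#[O+]; methanol, CO
Why: Palladium‑catalysed alkoxycarbonylation of enol triflates is reliable for hindered cyclohexenyl triflates and installs the one carbon that later becomes the alkyne carbon next to the oxirane.

Step 7
Reactants: 9 methyl (4R)-2,6,6-trimethyl-4-(triethylsilyloxy)cyclohex-1-ene-1-carboxylate
Product: 10 [(4R)-2,6,6-trimethyl-4-(triethylsilyloxy)cyclohex-1-en-1-yl]methanol
Conditions: i-Bu2AlH (2.5 equiv), CH2Cl2, −78 to 0 °C; aqueous potassium sodium tartrate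
Reagents that add atoms: none
Why: 1,2‑Reduction of the conjugated ester with i-Bu2AlH should give the allylic alcohol needed for directed epoxidation without touching the silyl ether.

Step 8
Reactants: 10 [(4R)-2,6,6-trimethyl-4-(triethylsilyloxy)cyclohex-1-en-1-yl]methanol
Product: 11 [(1R,4S,6R)-2,2,6-trimethyl-4-(triethylsilyloxy)-7-oxabicyclo[4.1.0]heptan-1-yl]methanol
Conditions: Ti(OiPr)4 (0.3 equiv), D-(−)-diethyl tartrate (0.36 equiv), t-BuOOH (2 equiv), 4 Å MS, CH2Cl2, −20 °C
Reagents that add atoms: tert-butyl hydroperoxide, CC(C)(C)OO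
Why: In the Katsuki–Sharpless asymmetric epoxidation the D‑(−)‑tartrate complex should deliver oxygen to the ring face anti to the silyloxy group, which is also the sterically open face, so both oxirane stereocentres are set by the reagent.

Step 9
Reactants: 11 [(1R,4S,6R)-2,2,6-trimethyl-4-(triethylsilyloxy)-7-oxabicyclo[4.1.0]heptan-1-yl]methanol
Product: 12 (1S,4S,6R)-2,2,6-trimethyl-4-(triethylsilyloxy)-7-oxabicyclo[4.1.0]heptane-1-carbaldehyde
Conditions: (n-Pr4N)RuO4 (5 mol%), NMO (1.5 equiv), 4 Å MS, CH2Cl2, rt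
Reagents that add atoms: none
Why: The Ley–Griffith oxidation is neutral, so the acid‑labile oxirane should survive, and the aldehyde cannot epimerise because its α‑carbon is quaternary.

Step 10
Reactants: 12 (1S,4S,6R)-2,2,6-trimethyl-4-(triethylsilyloxy)-7-oxabicyclo[4.1.0]heptane-1-carbaldehyde
Product: 13 (1R,4S,6R)-1-ethynyl-2,2,6-trimethyl-4-(triethylsilyloxy)-7-oxabicyclo[4.1.0]heptane
Conditions: dimethyl (1-diazo-2-oxopropyl)phosphonate, K2CO3, MeOH, 0 °C to rt
Reagents that add atoms: dimethyl (1-diazo-2-oxopropyl)phosphonate, CC(=O)C(=[N+]=[N-])P(=O)(OC)OC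
Why: Ohira–Bestmann homologation works on non‑enolisable aldehydes under mild carbonate conditions that should leave the oxirane and the secondary silyl ether intact.

Step 11
Reactants: 14 furan-2(5H)-one
Product: 16 3-bromofuran-2(5H)-one, via dibromolactone 15 (not isolated)
Conditions: Br2, CH2Cl2, 0 °C to rt; then Et3N, 0 °C
Reagents that add atoms: bromine, BrBr
Why: Anti addition of bromine to the enoate followed by E1cB loss of HBr (acidic C3–H, β‑bromide at C4 leaves) gives the α‑bromobutenolide regioselectively.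

Step 12
Reactants: 17 (E)-3-(tributylstannyl)prop-2-en-1-ol
Product: 18 (E)-3-(tributylstannyl)prop-2-enal
Conditions: MnO2 (excess), CH2Cl2, rt
Reagents that add atoms: none
Why: Allylic oxidation with MnO2 is neutral and should keep both the alkenyl–tin bond and the E geometry.

Step 13
Reactants: 18 (E)-3-(tributylstannyl)prop-2-enal; 19 2-(triphenylphosphoranylidene)propanal
Product: 20 (2E,4E)-2-methyl-5-(tributylstannyl)penta-2,4-dienal
Conditions: toluene, 80 °C
Reagents that add atoms: none
Why: The Wittig reaction of a stabilised formyl ylide is E‑selective, and the product enal is α‑branched and less electrophilic than 18, so a second olefination should not compete.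

Step 14
Reactants: 16 3-bromofuran-2(5H)-one; 20 (2E,4E)-2-methyl-5-(tributylstannyl)penta-2,4-dienal
Product: 23 (5Z)-3-bromo-5-[(2E,4E)-2-methyl-5-(tributylstannyl)penta-2,4-dien-1-ylidene]furan-2(5H)-one, via silyloxyfuran 21 (not isolated), via silyl aldol adduct 22 (not isolated)
Conditions: t-BuMe2SiOTf (1.3 equiv), i-Pr2NEt (3 equiv), CH2Cl2, 0 °C to rt; then DBU (2 equiv), rt
Reagents that add atoms: none
Why: In this one‑pot vinylogous Mukaiyama aldol addition and E1cB elimination the silyloxyfuran 21 adds through C5 to the silyl‑activated aldehyde and DBU then expels silanolate from 22 to give the thermodynamically preferred Z‑ylidene (chain cis to the ring oxygen), while the excess amine keeps the medium free of acid that could cleave the alkenyl–tin bond.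

Step 15
Reactants: 13 (1R,4S,6R)-1-ethynyl-2,2,6-trimethyl-4-(triethylsilyloxy)-7-oxabicyclo[4.1.0]heptane; 23 (5Z)-3-bromo-5-[(2E,4E)-2-methyl-5-(tributylstannyl)penta-2,4-dien-1-ylidene]furan-2(5H)-one
Product: 26 (5Z)-5-[(2E,4E)-2-methyl-5-(tributylstannyl)penta-2,4-dien-1-ylidene]-3-{(E)-2-[(1S,4S,6R)-2,2,6-trimethyl-4-(triethylsilyloxy)-7-oxabicyclo[4.1.0]heptan-1-yl]ethenyl}furan-2(5H)-one, via alkenylzirconocene 24 (not isolated), via alkenylzinc chloride 25 (not isolated)
Conditions: 13 (1.3 equiv), Cp2Zr(H)Cl (1.25 equiv), THF, rt; ZnCl2 (1.3 equiv), 0 °C; then 23 (1.0 equiv), Pd(PPh3)4 (5 mol%), THF, 0 °C to rt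
Reagents that add atoms: none
Why: Cis hydrozirconation of the terminal alkyne puts zirconium on the CH terminus (E alkene), and Zr‑to‑Zn exchange followed by Negishi coupling at the C3–Br bond proceeds with retention; transmetalation from zinc is far faster than Stille‑type transfer from the stannyl terminus, so the tin handle should survive.

Step 16
Reactants: 26 (5Z)-5-[(2E,4E)-2-methyl-5-(tributylstannyl)penta-2,4-dien-1-ylidene]-3-{(E)-2-[(1S,4S,6R)-2,2,6-trimethyl-4-(triethylsilyloxy)-7-oxabicyclo[4.1.0]heptan-1-yl]ethenyl}furan-2(5H)-one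
Product: 27 (5Z)-5-[(2E,4E)-5-iodo-2-methylpenta-2,4-dien-1-ylidene]-3-{(E)-2-[(1S,4S,6R)-2,2,6-trimethyl-4-(triethylsilyloxy)-7-oxabicyclo[4.1.0]heptan-1-yl]ethenyl}furan-2(5H)-one
Conditions: I2 (1.05 equiv), CH2Cl2, 0 °C, dark; aqueous Na2S2O3
Reagents that add atoms: iodine, II
Why: Iododestannylation is an ipso substitution with retention of alkene geometry and is much faster than any reaction of iodine with the electron‑poor polyene or the oxirane.

Step 17
Reactants: 8 triethyl({(1R)-3,5,5-trimethyl-4-[(3E)-3-methylhex-3-ene-1,5-diyn-1-yl]cyclohex-3-en-1-yl}oxy)silane; 27 (5Z)-5-[(2E,4E)-5-iodo-2-methylpenta-2,4-dien-1-ylidene]-3-{(E)-2-[(1S,4S,6R)-2,2,6-trimethyl-4-(triethylsilyloxy)-7-oxabicyclo[4.1.0]heptan-1-yl]ethenyl}furan-2(5H)-one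
Product: 30 3,3'-bis-O-(triethylsilyl)pyrrhoxanthinol, via dienylzirconocene 28 (not isolated), via dienylzinc chloride 29 (not isolated)
Conditions: 8 (1.3 equiv), Cp2Zr(H)Cl (1.25 equiv), THF, rt, dark; ZnCl2 (1.3 equiv), 0 °C; then 27 (1.0 equiv), Pd(PPh3)4 (5 mol%), THF, 0 °C to rt, dark
Reagents that add atoms: none
Why: Cp2Zr(H)Cl adds H–Zr cis across the terminal C≡CH of 8 with zirconium on the CH end to give the (E)-dienylzirconocene 28, ZnCl2 moves the dienyl group to zinc (29), and zerovalent palladium inserts into the C–I bond of 27, transmetalates with 29 and reductively eliminates to form the C(sp2)–C(sp2) bond with retention on both partners. The closest known reaction type is the one‑pot hydrozirconation/Negishi coupling of terminal enynes with (E)-iodoalkenes that is used to assemble all‑E polyenes, carotenoids included. No ring is closed and no stereocentre is created; the one new stereo‑element, the E geometry of the CH=CH next to the new bond, is fixed by the syn addition of Zr–H, and the other five stereodefined C=C bonds and the four stereocentres should pass unchanged because every elementary step is stereospecific at sp2 carbon. The step needs chemoselectivity for the terminal alkyne over the internal ring‑bound alkyne, which is secured by the tetrasubstituted ring alkene and the methyl‑bearing alkene that flank the internal triple bond and block the bulky Cp2Zr unit. It also needs the hydride never to meet the lactone, which is secured by consuming Cp2Zr(H)Cl with a small excess of 8 before 27 is added. The alkenylzinc chloride should tolerate the furanone carbonyl, the oxirane and both silyl ethers, and oxidative addition to the electron‑poor iodotriene should be far faster than ionisation of the fully substituted vinyl oxirane, so the left half needs no preformed alkenyl metal or halide, only a C≡CH group.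

Step 18
Reactants: 30 3,3'-bis-O-(triethylsilyl)pyrrhoxanthinol
Product: 31 pyrrhoxanthinol (CNP0180336.1)
Conditions: n-Bu4NF (4 equiv), AcOH (4 equiv), THF, 0 °C to rt, dark
Reagents that add atoms: none
Why: Acetic‑acid‑buffered fluoride should cleave secondary triethylsilyl ethers near neutrality, which avoids both acid‑induced rearrangement of the oxirane and base‑induced opening of the ylidenefuranone.

**Compound list**

1 | (4R,6R)-4-hydroxy-2,2,6-trimethylcyclohexan-1-one (actinol) | CC1(C)C[C@H](O)C[C@@H](C)C1=O | starting material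
2 | (4R,6R)-2,2,6-trimethyl-4-(triethylsilyloxy)cyclohexan-1-one | CC1(C)C[C@H](O[Si](CC)(CC)CC)C[C@@H](C)C1=O | intermediate
3 | lithium (4R)-2,6,6-trimethyl-4-(triethylsilyloxy)cyclohex-1-en-1-olate (formed in the flask) | CC1=C(O[Li])C(C)(C)C[C@H](O[Si](CC)(CC)CC)C1 | intermediate
4 | (4R)-2,6,6-trimethyl-4-(triethylsilyloxy)cyclohex-1-en-1-yl trifluoromethanesulfonate | CC1=C(OS(=O)(=O)C(F)(F)F)C(C)(C)C[C@H](O[Si](CC)(CC)CC)C1 | intermediate
5 | (2E)-3-methylpent-2-en-4-yn-1-ol | C#C/C(C)=C/CO | starting material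
6 | (2E)-3-methyl-5-[(4R)-2,6,6-trimethyl-4-(triethylsilyloxy)cyclohex-1-en-1-yl]pent-2-en-4-yn-1-ol | CC1=C(C#C/C(C)=C/CO)C(C)(C)C[C@H](O[Si](CC)(CC)CC)C1 | intermediate
7 | (2E)-3-methyl-5-[(4R)-2,6,6-trimethyl-4-(triethylsilyloxy)cyclohex-1-en-1-yl]pent-2-en-4-ynal | CC1=C(C#C/C(C)=C/C=O)C(C)(C)C[C@H](O[Si](CC)(CC)CC)C1 | intermediate
8 | triethyl({(1R)-3,5,5-trimethyl-4-[(3E)-3-methylhex-3-ene-1,5-diyn-1-yl]cyclohex-3-en-1-yl}oxy)silane (left half) | CC1=C(C#C/C(C)=C/C#C)C(C)(C)C[C@H](O[Si](CC)(CC)CC)C1 | intermediate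
9 | methyl (4R)-2,6,6-trimethyl-4-(triethylsilyloxy)cyclohex-1-ene-1-carboxylate | CC1=C(C(=O)OC)C(C)(C)C[C@H](O[Si](CC)(CC)CC)C1 | intermediate
10 | [(4R)-2,6,6-trimethyl-4-(triethylsilyloxy)cyclohex-1-en-1-yl]methanol | CC1=C(CO)C(C)(C)C[C@H](O[Si](CC)(CC)CC)C1 | intermediate
11 | [(1R,4S,6R)-2,2,6-trimethyl-4-(triethylsilyloxy)-7-oxabicyclo[4.1.0]heptan-1-yl]methanol (oxirane anti to the silyloxy group) | OC[C@@]12O[C@]1(C)C[C@@H](O[Si](CC)(CC)CC)CC2(C)C | intermediate
12 | (1S,4S,6R)-2,2,6-trimethyl-4-(triethylsilyloxy)-7-oxabicyclo[4.1.0]heptane-1-carbaldehyde | O=C[C@@]12O[C@]1(C)C[C@@H](O[Si](CC)(CC)CC)CC2(C)C | intermediate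
13 | (1R,4S,6R)-1-ethynyl-2,2,6-trimethyl-4-(triethylsilyloxy)-7-oxabicyclo[4.1.0]heptane | C#C[C@@]12O[C@]1(C)C[C@@H](O[Si](CC)(CC)CC)CC2(C)C | intermediate
14 | furan-2(5H)-one | O=C1OCC=C1 | starting material
15 | trans-3,4-dibromodihydrofuran-2(3H)-one (racemic, one enantiomer drawn, formed in the flask) | O=C1OC[C@H](Br)[C@H]1Br | intermediate
16 | 3-bromofuran-2(5H)-one | O=C1OCC=C1Br | intermediate
17 | (E)-3-(tributylstannyl)prop-2-en-1-ol | CCCC[Sn](CCCC)(CCCC)/C=C/CO | starting material
18 | (E)-3-(tributylstannyl)prop-2-enal | CCCC[Sn](CCCC)(CCCC)/C=C/C=O | intermediate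
19 | 2-(triphenylphosphoranylidene)propanal | CC(C=O)=P(c1ccccc1)(c1ccccc1)c1ccccc1 | starting material
20 | (2E,4E)-2-methyl-5-(tributylstannyl)penta-2,4-dienal | CCCC[Sn](CCCC)(CCCC)/C=C/C=C(C)/C=O | intermediate
21 | [(3-bromofuran-2-yl)oxy](tert-butyl)dimethylsilane (formed in the flask) | CC(C)(C)[Si](C)(C)Oc1occc1Br | intermediate
22 | 3-bromo-5-[(2E,4E)-1-(tert-butyldimethylsilyloxy)-2-methyl-5-(tributylstannyl)penta-2,4-dien-1-yl]furan-2(5H)-one (diastereomer mixture, formed in the flask) | CCCC[Sn](CCCC)(CCCC)/C=C/C=C(C)/C(O[Si](C)(C)C(C)(C)C)C1OC(=O)C(Br)=C1 | intermediate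
23 | (5Z)-3-bromo-5-[(2E,4E)-2-methyl-5-(tributylstannyl)penta-2,4-dien-1-ylidene]furan-2(5H)-one | CCCC[Sn](CCCC)(CCCC)/C=C/C=C(C)/C=C1C=C(Br)C(=O)O/1 | intermediate
24 | chlorobis(cyclopentadienyl){(E)-2-[(1S,4S,6R)-2,2,6-trimethyl-4-(triethylsilyloxy)-7-oxabicyclo[4.1.0]heptan-1-yl]ethenyl}zirconium (formed in the flask) | Cl[Zr](C1C=CC=C1)(C1C=CC=C1)/C=C/[C@@]12O[C@]1(C)C[C@@H](O[Si](CC)(CC)CC)CC2(C)C | intermediate
25 | chloro{(E)-2-[(1S,4S,6R)-2,2,6-trimethyl-4-(triethylsilyloxy)-7-oxabicyclo[4.1.0]heptan-1-yl]ethenyl}zinc (formed in the flask) | Cl[Zn]/C=C/[C@@]12O[C@]1(C)C[C@@H](O[Si](CC)(CC)CC)CC2(C)C | intermediate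
26 | (5Z)-5-[(2E,4E)-2-methyl-5-(tributylstannyl)penta-2,4-dien-1-ylidene]-3-{(E)-2-[(1S,4S,6R)-2,2,6-trimethyl-4-(triethylsilyloxy)-7-oxabicyclo[4.1.0]heptan-1-yl]ethenyl}furan-2(5H)-one | CCCC[Sn](CCCC)(CCCC)/C=C/C=C(C)/C=C1C=C(/C=C/[C@@]23O[C@]2(C)C[C@@H](O[Si](CC)(CC)CC)CC3(C)C)C(=O)O/1 | intermediate
27 | (5Z)-5-[(2E,4E)-5-iodo-2-methylpenta-2,4-dien-1-ylidene]-3-{(E)-2-[(1S,4S,6R)-2,2,6-trimethyl-4-(triethylsilyloxy)-7-oxabicyclo[4.1.0]heptan-1-yl]ethenyl}furan-2(5H)-one (right half) | I/C=C/C=C(C)/C=C1C=C(/C=C/[C@@]23O[C@]2(C)C[C@@H](O[Si](CC)(CC)CC)CC3(C)C)C(=O)O/1 | intermediate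
28 | chlorobis(cyclopentadienyl){(1E,3E)-4-methyl-6-[(4R)-2,6,6-trimethyl-4-(triethylsilyloxy)cyclohex-1-en-1-yl]hexa-1,3-dien-5-yn-1-yl}zirconium (formed in the flask) | CC1=C(C#C/C(C)=C/C=C/[Zr](Cl)(C2C=CC=C2)C2C=CC=C2)C(C)(C)C[C@H](O[Si](CC)(CC)CC)C1 | intermediate
29 | chloro{(1E,3E)-4-methyl-6-[(4R)-2,6,6-trimethyl-4-(triethylsilyloxy)cyclohex-1-en-1-yl]hexa-1,3-dien-5-yn-1-yl}zinc (formed in the flask) | CC1=C(C#C/C(C)=C/C=C/[Zn]Cl)C(C)(C)C[C@H](O[Si](CC)(CC)CC)C1 | intermediate
30 | 3,3'-bis-O-(triethylsilyl)pyrrhoxanthinol (target with both hydroxyl groups as triethylsilyl ethers) | CC1=C(C#C/C(C)=C/C=C/C=C/C=C(C)/C=C2C=C(/C=C/[C@@]34O[C@]3(C)C[C@@H](O[Si](CC)(CC)CC)CC4(C)C)C(=O)O/2)C(C)(C)C[C@H](O[Si](CC)(CC)CC)C1 | intermediate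
31 | pyrrhoxanthinol (CNP0180336.1) | CC1=C(C#C/C(C)=C/C=C/C=C/C=C(C)/C=C2C=C(/C=C/[C@@]34O[C@]3(C)C[C@@H](O)CC4(C)C)C(=O)O/2)C(C)(C)C[C@H](O)C1 | target

**Step count and risks**

Total step count: 18. Longest linear sequence: 11 steps (steps 1, 2, 6, 7, 8, 9, 10, 15, 16, 17, 18).

The three steps most likely to fail:

Step 17. What may go wrong: hydride addition to the internal alkyne or carry‑over of Zr–H that reduces the lactone, protonolysis of the dienylmetal before coupling, or geometric scrambling and homocoupling at palladium. The fallback reverses the polarity and uses a neutral Stille coupling. It sets out from aldehyde 7 and stannane 26 and comes back to the route at 30. Takai olefination of 7 (CrCl2, CHI3, THF, 0 °C) should give triethyl({(1R)-4-[(3E,5E)-6-iodo-3-methylhexa-3,5-dien-1-yn-1-yl]-3,5,5-trimethylcyclohex-3-en-1-yl}oxy)silane F1. F1 and 26 (step 16 is then skipped) are joined with Pd2(dba)3 and AsPh3 in NMP at rt in the dark to give 30.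

Step 15. What may go wrong: Lewis‑acid opening of the oxirane in the electron‑rich alkenylmetal by ZnCl2, or competing transfer of the stannyl terminus to palladium leading to oligomers. The fallback avoids zinc and uses an isolated boronate. It sets out from 13 and 23 and comes back at 26. Zirconium‑catalysed hydroboration of 13 (pinacolborane, Cp2Zr(H)Cl 10 mol%, Et3N, rt) should give 2-{(E)-2-[(1S,4S,6R)-2,2,6-trimethyl-4-(triethylsilyloxy)-7-oxabicyclo[4.1.0]heptan-1-yl]ethenyl}-4,4,5,5-tetramethyl-1,3,2-dioxaborolane F2. Suzuki–Miyaura coupling of F2 with 23 (Pd(dppf)Cl2, K3PO4, THF–H2O, rt) then gives 26.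

Step 14. What may go wrong: loss of the tributylstannyl group through adventitious acid from the silyl triflate, or poor control of ylidene geometry in the elimination. The fallback replaces the acid‑mediated cascade by a fluoride‑triggered aldol addition and a separate sulfonate elimination. It sets out from 16 and 20 and comes back at 23. Silylation of 16 (Me3SiCl, Et3N, CH2Cl2) gives [(3-bromofuran-2-yl)oxy]trimethylsilane F3. Vinylogous aldol addition of F3 to 20 (n-Bu4NF catalytic, THF, −78 °C, aqueous work‑up) gives 3-bromo-5-[(2E,4E)-1-hydroxy-2-methyl-5-(tributylstannyl)penta-2,4-dien-1-yl]furan-2(5H)-one F4. Mesylation and elimination (MsCl, Et3N, then DBU, CH2Cl2, 0 °C) then deliver 23.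

**Further compounds**

F1 | step 17 | triethyl({(1R)-4-[(3E,5E)-6-iodo-3-methylhexa-3,5-dien-1-yn-1-yl]-3,5,5-trimethylcyclohex-3-en-1-yl}oxy)silane | CC1=C(C#C/C(C)=C/C=C/I)C(C)(C)C[C@H](O[Si](CC)(CC)CC)C1
F2 | step 15 | 2-{(E)-2-[(1S,4S,6R)-2,2,6-trimethyl-4-(triethylsilyloxy)-7-oxabicyclo[4.1.0]heptan-1-yl]ethenyl}-4,4,5,5-tetramethyl-1,3,2-dioxaborolane | CC1(C)OB(/C=C/[C@@]23O[C@]2(C)C[C@@H](O[Si](CC)(CC)CC)CC3(C)C)OC1(C)C
F3 | step 14 | [(3-bromofuran-2-yl)oxy]trimethylsilane | C[Si](C)(C)Oc1occc1Br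
F4 | step 14 | 3-bromo-5-[(2E,4E)-1-hydroxy-2-methyl-5-(tributylstannyl)penta-2,4-dien-1-yl]furan-2(5H)-one (diastereomer mixture) | CCCC[Sn](CCCC)(CCCC)/C=C/C=C(C)/C(O)C1OC(=O)C(Br)=C1
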